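## Retrosynthetic overview

1. Target 16 ← methyl esterification and Jones oxidation of a CH2OTBS group; the α-methyl stereocentre is carried through from (S)-Roche ester.
2. The 1,2-dioxane (the only ring formed in the route) ← diimide reduction of a 3,6-dihydro-1,2-dioxine ← [4+2] cycloaddition of singlet oxygen to the (3Z,5E)-diene 12, which sets C3 and C6 together under control of the Roche stereocentre.
3. Diene 12 ← Julia–Kocienski olefination of (Z)-keto-enal 6 with Roche-derived PT-sulfone 11.
4. Enal 6 ← dihydro-β-ionone: methyl ketone → 2-alkynoate, syn-addition of Me2CuLi to fix the Z-trisubstituted alkene, then allylic oxidation of the ring to the enone. The enone also protects the ring alkene from singlet oxygen.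

Assumption: the target SMILES is the (2R,3S,6R) isomer, with the C3 side chain cis to the C6 methyl. Dioxane numbering used throughout: O1–O2–C3(H)–C4–C5–C6(Me).

## Route

**Step 1**
Reactants: 1, dihydro-β-ionone [4-(2,6,6-trimethylcyclohex-1-en-1-yl)butan-2-one]
Product: 2, methyl 5-(2,6,6-trimethylcyclohex-1-en-1-yl)pent-2-ynoate
Conditions: LDA, THF, −78 °C; ClP(O)(OEt)2, −78 °C → rt; LDA (2.3 equiv), −78 °C → rt; then ClCO2Me (excess), −78 → 0 °C
Reagents that add atoms: methyl chloroformate, COC(=O)Cl
Why: Negishi enol-phosphate elimination (kinetic methyl enolate → enol phosphate → lithium acetylide) followed by in-situ C-acylation gives the 2-alkynoate; no stereocentre is involved.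

**Step 2**
Reactants: 2
Product: 3, methyl (2Z)-3-methyl-5-(2,6,6-trimethylcyclohex-1-en-1-yl)pent-2-enoate
Conditions: Me2CuLi (1.2 equiv), THF, −78 °C; MeOH quench at −78 °C
Reagents that add atoms: lithium dimethylcuprate, [Li+].C[Cu-]C
Why: Syn-carbocupration (cuprate conjugate addition to a 2-alkynoate) puts Me and Cu cis, so after cold protonation the ring-bearing chain is cis to CO2Me (Z, typically ≥95:5).

**Step 3**
Reactants: 3
Product: 4, methyl (2Z)-3-methyl-5-(2,6,6-trimethyl-3-oxocyclohex-1-en-1-yl)pent-2-enoate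
Conditions: CrO3, 3,5-dimethylpyrazole, CH2Cl2, −20 °C
Reagents that add atoms: chromium trioxide, O=[Cr](=O)=O
Why: Cr(VI) allylic oxidation attacks the ring CH2 of the electron-rich tetrasubstituted alkene to give the ring enone, while the electron-poor enoate alkene and its γ-positions are spared.

**Step 4**
Reactants: 4
Product: 5, (2Z)-5-(3-hydroxy-2,6,6-trimethylcyclohex-1-en-1-yl)-3-methylpent-2-en-1-ol (racemic at the ring carbinol, which is removed in step 5)
Conditions: DIBAL-H (5 equiv), CH2Cl2, −78 → 0 °C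
Reagents that add atoms: none
Why: DIBAL 1,2-reduction of the enoate and the enone gives the bis-allylic diol without touching the Z-alkene geometry.

**Step 5**
Reactants: 5
Product: 6, (2Z)-3-methyl-5-(2,6,6-trimethyl-3-oxocyclohex-1-en-1-yl)pent-2-enal
Conditions: Dess–Martin periodinane (3 equiv), NaHCO3, CH2Cl2, 0 °C → rt; use directly
Reagents that add atoms: none
Why: Buffered Dess–Martin oxidation converts both allylic alcohols to carbonyls under non-isomerising conditions, restoring the ring enone and giving the Z-enal.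

**Step 6**
Reactants: 7, methyl (S)-3-hydroxy-2-methylpropanoate [(S)-Roche ester]
Product: 8, methyl (S)-3-[(tert-butyldimethylsilyl)oxy]-2-methylpropanoate
Conditions: TBSCl, imidazole, DMF, rt
Reagents that add atoms: TBSCl, CC(C)(C)[Si](C)(C)Cl
Why: Standard silylation of the primary alcohol; the purchased stereocentre is untouched.

**Step 7**
Reactants: 8
Product: 9, (R)-3-[(tert-butyldimethylsilyl)oxy]-2-methylpropan-1-ol
Conditions: DIBAL-H (2.2 equiv), CH2Cl2, −78 → 0 °C
Reagents that add atoms: none
Why: Ester reduction to the primary alcohol without epimerisation (the descriptor changes by CIP priority only).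

**Step 8**
Reactants: 9
Product: 10, 5-{[(2S)-3-[(tert-butyldimethylsilyl)oxy]-2-methylpropyl]sulfanyl}-1-phenyl-1H-tetrazole
Conditions: 1-phenyl-1H-tetrazole-5-thiol, PPh3, DIAD, THF, 0 °C → rt
Reagents that add atoms: 1-phenyl-1H-tetrazole-5-thiol, Sc1nnnn1-c1ccccc1
Why: Mitsunobu thioetherification at the primary carbon; the stereocentre is not involved.

**Step 9**
Reactants: 10
Product: 11, 5-{[(2S)-3-[(tert-butyldimethylsilyl)oxy]-2-methylpropyl]sulfonyl}-1-phenyl-1H-tetrazole
Conditions: (NH4)6Mo7O24·4H2O (cat.), 30% H2O2, EtOH, 0 °C → rt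
Reagents that add atoms: hydrogen peroxide, OO
Why: Molybdate-catalysed sulfide-to-sulfone oxidation, which the TBS ether tolerates.

**Step 10**
Reactants: 11 (1.2 equiv) and 6
Product: 12, 3-[(3Z,5E,7R)-8-[(tert-butyldimethylsilyl)oxy]-3,7-dimethylocta-3,5-dien-1-yl]-2,4,4-trimethylcyclohex-2-en-1-one
Conditions: 11, KHMDS, DME, −60 °C, 30 min; then 6, −60 °C → rt
Reagents that add atoms: none
Why: Julia–Kocienski olefination of an alkyl PT-sulfone with an enal gives the new disubstituted alkene E-selectively; the aldehyde reacts in preference to the hindered enone, and the Z-alkene and the stereocentre are carried through.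

**Step 11**
Reactants: 12
Product: 13, (3S,6R)-3-[(2S)-1-[(tert-butyldimethylsilyl)oxy]propan-2-yl]-6-methyl-6-[2-(2,6,6-trimethyl-3-oxocyclohex-1-en-1-yl)ethyl]-3,6-dihydro-1,2-dioxine (major diastereomer, isolated by chromatography)
Conditions: O2, TPP (1 mol %), visible light (>500 nm), CCl4, 0 °C
Reagents that add atoms: oxygen, O=O
Why: Suprafacial [4+2] cycloaddition of singlet oxygen to the s-cis diene: the 3Z,5E geometry places the C3 side chain and the C6 methyl both "outside", hence cis on the ring. With the allylic C–H in the diene plane, O2 adds anti to the bulky CH2OTBS group, giving the 2,3-syn (3S,6R) adduct as the major isomer; I expect only moderate selectivity, so the minor isomers are removed by chromatography. The s-trans ring enone is inert to 1O2, and TPP cannot sensitise diene isomerisation.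

**Step 12**
Reactants: 13
Product: 14, (3S,6R)-3-[(2S)-1-[(tert-butyldimethylsilyl)oxy]propan-2-yl]-6-methyl-6-[2-(2,6,6-trimethyl-3-oxocyclohex-1-en-1-yl)ethyl]-1,2-dioxane
Conditions: KO2CN=NCO2K (excess), AcOH, CH2Cl2/MeOH, 0 °C → rt
Reagents that add atoms: none
Why: Diimide reduces the cis-disubstituted ring alkene without cleaving the O–O bond (as with ascaridole) and does not touch the tetrasubstituted enone; the stereocentres are unaffected.

**Step 13**
Reactants: 14
Product: 15, (2R)-2-{(3S,6R)-6-methyl-6-[2-(2,6,6-trimethyl-3-oxocyclohex-1-en-1-yl)ethyl]-1,2-dioxan-3-yl}propanoic acid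
Conditions: Jones reagent (CrO3, H2SO4, H2O), acetone, 0 °C → rt
Reagents that add atoms: chromium trioxide, O=[Cr](=O)=O; water, O
Why: Jones conditions cleave the primary TBS ether and oxidise it directly to the acid; the acidic medium avoids base-induced retro-peroxy-Michael or Kornblum–DeLaMare cleavage and C2 epimerisation, and dialkyl peroxides and enones survive Cr(VI).

**Step 14**
Reactants: 15
Product: 16, methyl diacarnoate A [methyl (2R)-2-{(3S,6R)-6-methyl-6-[2-(2,6,6-trimethyl-3-oxocyclohex-1-en-1-yl)ethyl]-1,2-dioxan-3-yl}propanoate]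
Conditions: TMSCHN2, MeOH/PhMe, 0 °C
Reagents that add atoms: trimethylsilyldiazomethane, C[Si](C)(C)C=[N+]=[N-]
Why: Neutral, base-free O-methylation of the acid leaves the peroxide and the α-stereocentre untouched.

## Compound list

1 | dihydro-β-ionone | CC(=O)CCC1=C(C)CCCC1(C)C | starting material
2 | methyl 5-(2,6,6-trimethylcyclohex-1-en-1-yl)pent-2-ynoate | COC(=O)C#CCCC1=C(C)CCCC1(C)C | intermediate
3 | methyl (2Z)-3-methyl-5-(2,6,6-trimethylcyclohex-1-en-1-yl)pent-2-enoate | COC(=O)/C=C(/C)CCC1=C(C)CCCC1(C)C | intermediate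
4 | methyl (2Z)-3-methyl-5-(2,6,6-trimethyl-3-oxocyclohex-1-en-1-yl)pent-2-enoate | COC(=O)/C=C(/C)CCC1=C(C)C(=O)CCC1(C)C | intermediate
5 | (2Z)-5-(3-hydroxy-2,6,6-trimethylcyclohex-1-en-1-yl)-3-methylpent-2-en-1-ol (racemic carbinol) | OC/C=C(/C)CCC1=C(C)C(O)CCC1(C)C | intermediate
6 | (2Z)-3-methyl-5-(2,6,6-trimethyl-3-oxocyclohex-1-en-1-yl)pent-2-enal | O=C/C=C(/C)CCC1=C(C)C(=O)CCC1(C)C | intermediate
7 | methyl (S)-3-hydroxy-2-methylpropanoate, (S)-Roche ester | COC(=O)[C@@H](C)CO | starting material
8 | methyl (S)-3-(TBS-oxy)-2-methylpropanoate | COC(=O)[C@@H](C)CO[Si](C)(C)C(C)(C)C | intermediate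
9 | (R)-3-(TBS-oxy)-2-methylpropan-1-ol | OC[C@@H](C)CO[Si](C)(C)C(C)(C)C | intermediate
10 | 5-{[(2S)-3-(TBS-oxy)-2-methylpropyl]sulfanyl}-1-phenyl-1H-tetrazole | CC(C)(C)[Si](C)(C)OC[C@H](C)CSc1nnnn1-c1ccccc1 | intermediate
11 | 5-{[(2S)-3-(TBS-oxy)-2-methylpropyl]sulfonyl}-1-phenyl-1H-tetrazole | CC(C)(C)[Si](C)(C)OC[C@H](C)CS(=O)(=O)c1nnnn1-c1ccccc1 | intermediate
12 | 3-[(3Z,5E,7R)-8-(TBS-oxy)-3,7-dimethylocta-3,5-dien-1-yl]-2,4,4-trimethylcyclohex-2-en-1-one | CC1=C(CC/C(C)=C\C=C\[C@@H](C)CO[Si](C)(C)C(C)(C)C)C(C)(C)CCC1=O | intermediate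
13 | (3S,6R)-3-[(2S)-1-(TBS-oxy)propan-2-yl]-6-methyl-6-[2-(2,6,6-trimethyl-3-oxocyclohex-1-en-1-yl)ethyl]-3,6-dihydro-1,2-dioxine | CC(C)(C)[Si](C)(C)OC[C@H](C)[C@@H]1C=C[C@@](C)(CCC2=C(C)C(=O)CCC2(C)C)OO1 | intermediate
14 | (3S,6R)-3-[(2S)-1-(TBS-oxy)propan-2-yl]-6-methyl-6-[2-(2,6,6-trimethyl-3-oxocyclohex-1-en-1-yl)ethyl]-1,2-dioxane | CC(C)(C)[Si](C)(C)OC[C@H](C)[C@@H]1CC[C@@](C)(CCC2=C(C)C(=O)CCC2(C)C)OO1 | intermediate
15 | (2R)-2-{(3S,6R)-6-methyl-6-[2-(2,6,6-trimethyl-3-oxocyclohex-1-en-1-yl)ethyl]-1,2-dioxan-3-yl}propanoic acid | OC(=O)[C@H](C)[C@@H]1CC[C@@](C)(CCC2=C(C)C(=O)CCC2(C)C)OO1 | intermediate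
16 | methyl diacarnoate A | COC(=O)[C@H](C)[C@@H]1CC[C@@](C)(CCC2=C(C)C(=O)CCC2(C)C)OO1 | target

## Summary

Total steps: 14. Longest linear sequence: 10 (steps 1–5, then 10–14).

Three steps most likely to fail:

1. **Step 11, singlet-oxygen [4+2].** The trisubstituted diene terminus has an "inside" alkyl group, so ene reaction and stepwise (zwitterionic) addition with loss of Z/E information can compete, and facial selectivity from the Roche centre is only moderate. Fallback: build the ring without the diene, by Co(II)/Et3SiH/O2 (Mukaiyama–Isayama) hydroperoxysilylation of the corresponding 1,1-disubstituted alkene, then desilylation and intramolecular peroxy-Michael addition onto an (E)-2-methyl-enoate, with diastereomer separation.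
2. **Step 10, Julia–Kocienski coupling.** Risks are E/Z erosion at the new alkene and base-induced Z→E isomerisation or γ-deprotonation of enal 6. Fallback: reverse the polarity, converting the Z-allylic alcohol to an allylic phosphonate or diphenylphosphine oxide and performing an E-selective Horner-type olefination with the (S)-Roche aldehyde.
3. **Step 3, allylic oxidation.** Risks are regioselectivity (ring CH2 versus exocyclic allylic CH2 or CH3) and modest yield. Fallback: assemble the oxidised ring directly by Stork–Danheiser addition of a protected but-3-ynyl-lithium to 3-isobutoxy-2,6,6-trimethylcyclohex-2-enone with acidic hydrolysis, then carbomethoxylate the alkyne and add Me2CuLi.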